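**Retrosynthetic overview**
1. Target 23 ⇐ hydroxyl-directed epoxidation of cycloheptenol 22 ⇐ ring-closing metathesis (C8=C9) of diene 21.
2. 21 ⇐ reagent-controlled vinylation (divinylzinc 20) of the C-10 aldehyde 17 ⇐ angeloylation of diol-aldehyde 13 with mixed anhydride 16.
3. 13 ⇐ isopropyl addition and acetal hydrolysis of ketone 11 ⇐ three-component union of enone 5, a methyl nucleophile and aldehyde 9 (asymmetric conjugate addition–aldol; sets C-1, C-5, C-6).
4. 5 ⇐ Stetter reaction and aldol condensation (methyl vinyl ketone + dimethoxyacetaldehyde); 9 ⇐ glycidol + isopropenyl Grignard, then glycol cleavage; 16 and 20 are made in parallel.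
5. Ring order: cyclopentenone (step 2) → cycloheptene by RCM (step 11) → epoxide (step 12).

Assumption: the target is taken exactly as the given SMILES; C-n labels in the text are daucane locants (C-1 angular quaternary carbon, C-4 isopropyl carbinol, C-5 ring-fusion CH, C-6 ester carbinol, C-8/C-9 epoxide, C-10 free carbinol).

**Step 1**
Reactants: 1 but-3-en-2-one (methyl vinyl ketone); 2 2,2-dimethoxyacetaldehyde
Product: 3 1,1-dimethoxyhexane-2,5-dione
Conditions: 3-benzyl-5-(2-hydroxyethyl)-4-methylthiazolium chloride (10 mol %), Et3N (cat.), EtOH, 80 °C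
Reagents that add atoms: none
Why: Stetter reaction: the thiazolium carbene turns the aldehyde into an acyl-anion equivalent that adds 1,4 to the enone, giving the 1,4-diketone (no stereocentre).

**Step 2**
Reactants: 3 1,1-dimethoxyhexane-2,5-dione
Product: 5 3-(dimethoxymethyl)cyclopent-2-en-1-one, via aldol adduct 4 (not isolated)
Conditions: 2% aq NaOH, EtOH, reflux
Reagents that add atoms: none
Why: Intramolecular aldol condensation: only the methyl-ketone enolate can close a five-membered ring that dehydrates to the conjugated enone (the dihydrojasmone-type cyclisation); no stereocentre.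

**Step 3**
Reactants: 6 (±)-glycidol; 7 isopropenylmagnesium bromide
Product: 8 (±)-4-methylpent-4-ene-1,2-diol
Conditions: 7 (2.5 equiv), CuI (10 mol %), THF, −30 → 0 °C; aq NH4Cl
Reagents that add atoms: none
Why: Copper-catalysed Grignard opening of the epoxide at its unsubstituted terminus (SN2); the racemic carbinol centre is destroyed in step 4.

**Step 4**
Reactants: 8 (±)-4-methylpent-4-ene-1,2-diol
Product: 9 3-methylbut-3-enal
Conditions: NaIO4, CH2Cl2/H2O, 0 °C → rt; taken on as a dried Et2O solution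
Reagents that add atoms: none
Why: Malaprade glycol cleavage releases the β,γ-unsaturated aldehyde under neutral conditions, which avoids isomerisation to the conjugated enal.

**Step 5**
Reactants: 5 3-(dimethoxymethyl)cyclopent-2-en-1-one; 9 3-methylbut-3-enal
Product: 11 (2S,3S)-3-(dimethoxymethyl)-2-[(1S)-1-hydroxy-3-methylbut-3-en-1-yl]-3-methylcyclopentan-1-one, via bromomagnesium enolate 10 (not isolated)
Conditions: MeMgBr (1.3 equiv), Cu(OTf)2 (5 mol %), chiral imidazolinium-derived NHC ligand (6 mol %, enantiomer giving Re-face attack at C-3 of the enone), Et2O, −30 °C; then 9 (1.5 equiv), −78 °C; aq NH4Cl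
Reagents that add atoms: methylmagnesium bromide, C[Mg]Br
Why: Copper-catalysed asymmetric conjugate addition sets the quaternary C-1 under ligand control, and the regiodefined cyclic (E)-enolate then reacts in a Zimmerman–Traxler aldol on the face anti to the bulky CH(OMe)2 group, giving the trans C-5 centre and the anti (6S) carbinol.

**Step 6**
Reactants: 11 (2S,3S)-3-(dimethoxymethyl)-2-[(1S)-1-hydroxy-3-methylbut-3-en-1-yl]-3-methylcyclopentan-1-one
Product: 13 (1S,2S,3R)-3-hydroxy-2-[(1S)-1-hydroxy-3-methylbut-3-en-1-yl]-1-methyl-3-(propan-2-yl)cyclopentane-1-carbaldehyde, via acetal diol 12 (not isolated)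
Conditions: i-PrMgCl (3.5 equiv), LaCl3·2LiCl (1.1 equiv), THF, −78 → −20 °C; then 1 M aq HCl, THF, rt
Reagents that add atoms: isopropylmagnesium chloride, CC(C)[Mg]Cl; water, O
Why: Lanthanide-promoted Grignard 1,2-addition (suppresses enolisation and reduction) attacks the ketone face anti to the adjacent C-5 side chain, setting 4R with OH cis to that chain, and the acidic work-up hydrolyses the dimethyl acetal to the C-10 aldehyde.

**Step 7**
Reactants: 14 angelic acid; 15 2,4,6-trichlorobenzoyl chloride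
Product: 16 (2Z)-2-methylbut-2-enoic 2,4,6-trichlorobenzoic anhydride
Conditions: Et3N (1.1 equiv), toluene, rt; filter
Reagents that add atoms: none
Why: Yamaguchi mixed-anhydride formation activates angelic acid without Z→E isomerisation.

**Step 8**
Reactants: 13 (1S,2S,3R)-3-hydroxy-2-[(1S)-1-hydroxy-3-methylbut-3-en-1-yl]-1-methyl-3-(propan-2-yl)cyclopentane-1-carbaldehyde; 16 (2Z)-2-methylbut-2-enoic 2,4,6-trichlorobenzoic anhydride
Product: 17 (1S)-1-[(1S,2S,5R)-2-formyl-5-hydroxy-2-methyl-5-(propan-2-yl)cyclopentyl]-3-methylbut-3-en-1-yl (2Z)-2-methylbut-2-enoate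
Conditions: toluene, 80 °C
Reagents that add atoms: none
Why: Yamaguchi-type esterification under base-free thermal conditions acylates only the secondary C-6 hydroxyl (the tertiary OH and the non-enolisable aldehyde are inert) and keeps the angelate Z.

**Step 9**
Reactants: 18 vinylmagnesium bromide; 19 zinc chloride
Product: 20 divinylzinc
Conditions: 18 (2 equiv), THF/Et2O, 0 °C → rt; 1,4-dioxane, filter
Reagents that add atoms: none
Why: Transmetalation (salt metathesis) gives the salt-free dialkenylzinc needed for ligand-accelerated carbonyl addition.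

**Step 10**
Reactants: 17 (1S)-1-[(1S,2S,5R)-2-formyl-5-hydroxy-2-methyl-5-(propan-2-yl)cyclopentyl]-3-methylbut-3-en-1-yl (2Z)-2-methylbut-2-enoate; 20 divinylzinc
Product: 21 (1S)-1-[(1S,2R,5S)-2-hydroxy-5-[(1R)-1-hydroxyprop-2-en-1-yl]-5-methyl-2-(propan-2-yl)cyclopentyl]-3-methylbut-3-en-1-yl (2Z)-2-methylbut-2-enoate
Conditions: 20 (3 equiv), (+)-DAIB (15 mol %; the antipode of the ligand that gives (S)-1-phenylpropanol from PhCHO/Et2Zn), toluene, −20 → 0 °C; aq NH4Cl
Reagents that add atoms: none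
Why: Amino-alcohol-catalysed asymmetric vinylzinc addition (Noyori/Oppolzer type) delivers vinyl to the Re face of the aldehyde under reagent control, setting the (R)-carbinol at C-10, and the organozinc does not touch the angelate ester.

**Step 11**
Reactants: 21 (1S)-1-[(1S,2R,5S)-2-hydroxy-5-[(1R)-1-hydroxyprop-2-en-1-yl]-5-methyl-2-(propan-2-yl)cyclopentyl]-3-methylbut-3-en-1-yl (2Z)-2-methylbut-2-enoate
Product: 22 (3R,3aS,4S,8R,8aS)-3,8-dihydroxy-6,8a-dimethyl-3-(propan-2-yl)-1,2,3,3a,4,5,8,8a-octahydroazulen-4-yl (2Z)-2-methylbut-2-enoate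
Conditions: Grubbs II (10 mol %), 1,4-benzoquinone (20 mol %), CH2Cl2 (2 mM), 40 °C
Reagents that add atoms: none
Why: Ring-closing metathesis between the vinyl carbinol and the methallyl olefin closes the seven-membered ring as the trisubstituted C8=C9 alkene (necessarily cis in the ring), while the trisubstituted, electron-poor angelate is inert; no stereocentre is touched.

**Step 12**
Reactants: 22 (3R,3aS,4S,8R,8aS)-3,8-dihydroxy-6,8a-dimethyl-3-(propan-2-yl)-1,2,3,3a,4,5,8,8a-octahydroazulen-4-yl (2Z)-2-methylbut-2-enoate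
Product: 23 target
Conditions: VO(acac)2 (5 mol %), t-BuOOH (1.5 equiv), CH2Cl2, 0 °C → rt
Reagents that add atoms: tert-butyl hydroperoxide, CC(C)(C)OO
Why: Sharpless–Michaelson vanadium-catalysed hydroxyl-directed epoxidation delivers oxygen to the C8=C9 face syn to the allylic C-10 hydroxyl, setting 8R,9S, and leaves the electron-poor angelate untouched.

**Compound list**
1 | but-3-en-2-one (methyl vinyl ketone) | C=CC(C)=O | starting material
2 | 2,2-dimethoxyacetaldehyde | COC(OC)C=O | starting material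
3 | 1,1-dimethoxyhexane-2,5-dione | COC(OC)C(=O)CCC(C)=O | intermediate
4 | 3-(dimethoxymethyl)-3-hydroxycyclopentan-1-one (racemic aldol adduct) | COC(OC)C1(O)CCC(=O)C1 | intermediate
5 | 3-(dimethoxymethyl)cyclopent-2-en-1-one | COC(OC)C1=CC(=O)CC1 | intermediate
6 | (±)-glycidol (oxiran-2-ylmethanol) | OCC1CO1 | starting material
7 | isopropenylmagnesium bromide | C=C(C)[Mg]Br | starting material
8 | (±)-4-methylpent-4-ene-1,2-diol | C=C(C)CC(O)CO | intermediate
9 | 3-methylbut-3-enal | C=C(C)CC=O | intermediate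
10 | bromomagnesium (3S)-3-(dimethoxymethyl)-3-methylcyclopent-1-en-1-olate | C1=C(O[Mg]Br)CC[C@]1(C)C(OC)OC | intermediate
11 | (2S,3S)-3-(dimethoxymethyl)-2-[(1S)-1-hydroxy-3-methylbut-3-en-1-yl]-3-methylcyclopentan-1-one | C=C(C)C[C@H](O)[C@H]1C(=O)CC[C@]1(C)C(OC)OC | intermediate
12 | (1R,2S,3S)-3-(dimethoxymethyl)-2-[(1S)-1-hydroxy-3-methylbut-3-en-1-yl]-3-methyl-1-(propan-2-yl)cyclopentan-1-ol | C=C(C)C[C@H](O)[C@H]1[C@](O)(C(C)C)CC[C@]1(C)C(OC)OC | intermediate
13 | (1S,2S,3R)-3-hydroxy-2-[(1S)-1-hydroxy-3-methylbut-3-en-1-yl]-1-methyl-3-(propan-2-yl)cyclopentane-1-carbaldehyde | C=C(C)C[C@H](O)[C@H]1[C@](O)(C(C)C)CC[C@]1(C)C=O | intermediate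
14 | angelic acid, (2Z)-2-methylbut-2-enoic acid | C/C=C(/C)C(=O)O | starting material
15 | 2,4,6-trichlorobenzoyl chloride | O=C(Cl)c1c(Cl)cc(Cl)cc1Cl | starting material
16 | (2Z)-2-methylbut-2-enoic 2,4,6-trichlorobenzoic anhydride | C/C=C(/C)C(=O)OC(=O)c1c(Cl)cc(Cl)cc1Cl | intermediate
17 | (1S)-1-[(1S,2S,5R)-2-formyl-5-hydroxy-2-methyl-5-(propan-2-yl)cyclopentyl]-3-methylbut-3-en-1-yl (2Z)-2-methylbut-2-enoate | C=C(C)C[C@H](OC(=O)/C(C)=C\C)[C@H]1[C@](O)(C(C)C)CC[C@]1(C)C=O | intermediate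
18 | vinylmagnesium bromide | C=C[Mg]Br | starting material
19 | zinc chloride | Cl[Zn]Cl | starting material
20 | divinylzinc | C=C[Zn]C=C | intermediate
21 | (1S)-1-[(1S,2R,5S)-2-hydroxy-5-[(1R)-1-hydroxyprop-2-en-1-yl]-5-methyl-2-(propan-2-yl)cyclopentyl]-3-methylbut-3-en-1-yl (2Z)-2-methylbut-2-enoate | C=C(C)C[C@H](OC(=O)/C(C)=C\C)[C@H]1[C@](O)(C(C)C)CC[C@]1(C)[C@H](O)C=C | intermediate
22 | (3R,3aS,4S,8R,8aS)-3,8-dihydroxy-6,8a-dimethyl-3-(propan-2-yl)-1,2,3,3a,4,5,8,8a-octahydroazulen-4-yl (2Z)-2-methylbut-2-enoate | C/C=C(/C)C(=O)O[C@H]1CC(C)=C[C@@H](O)[C@@]2(C)CC[C@@](O)(C(C)C)[C@H]12 | intermediate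
23 | (1S,4R,5S,6S,8R,9S,10S)-8,9-epoxy-4,10-dihydroxydaucan-6-yl (2Z)-2-methylbut-2-enoate; 6-OAng, epoxide and 10-OH all cis to H-5, 4-OH cis to the angular methyl (C-10 reads S here only because C-9 now outranks C-1) | C/C=C(/C)C(=O)O[C@H]1C[C@@]2(C)O[C@H]2[C@@H](O)[C@@]2(C)CC[C@@](O)(C(C)C)[C@H]12 | target

**Step count**
Total step count: 12.
Longest linear sequence: 8 steps (1 → 2 → 5 → 6 → 8 → 10 → 11 → 12; the aldehyde arm 3 → 4 → 5 → 6 → 8 → 10 → 11 → 12 is equally long). This is two thirds of the total; steps 7 and 9 run in parallel.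

**Three steps most likely to fail**

(i) Step 5. Risk: enantio- and diastereocontrol of a one-pot Grignard conjugate addition–aldol on a cyclopentenone carrying a β-acetal, with an enolisable β,γ-unsaturated aldehyde as electrophile. The fallback sets out from 5 and splits the coupling into two stages. Copper-catalysed conjugate addition of Me3Al (CuTC, chiral phosphoramidite, Et2O, −30 °C) with an Ac2O quench gives the isolable enol ester (3S)-3-(dimethoxymethyl)-3-methylcyclopent-1-en-1-yl acetate F1, whose ee can be assayed and upgraded. MeLi (2 equiv, THF, 0 °C) then releases lithium (3S)-3-(dimethoxymethyl)-3-methylcyclopent-1-en-1-olate F2 regiospecifically. After exchange with MgBr2·OEt2 this is combined with 9 at −78 °C, and the fallback comes back to the route at 11.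

(ii) Step 10. Risk: reagent control may be eroded at a neopentyl aldehyde flanked by three stereocentres and a zinc alkoxide. The fallback sets out from 17. Vinylmagnesium bromide (THF, −78 °C) gives 21 mixed with its C-10 epimer (1S)-1-[(1S,2R,5S)-2-hydroxy-5-[(1S)-1-hydroxyprop-2-en-1-yl]-5-methyl-2-(propan-2-yl)cyclopentyl]-3-methylbut-3-en-1-yl (2Z)-2-methylbut-2-enoate F3. Dess–Martin oxidation of the mixture converges on the vinyl ketone (1S)-1-[(1S,2R,5S)-2-hydroxy-5-methyl-5-(prop-2-enoyl)-2-(propan-2-yl)cyclopentyl]-3-methylbut-3-en-1-yl (2Z)-2-methylbut-2-enoate F4. Reduction with (S)-Me-CBS and catecholborane (toluene, −78 °C; the quaternary carbon acts as the large group) returns to the route at 21.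

(iii) Step 11. Risk: both olefins are hindered, and the free neopentyl allylic alcohol can bind ruthenium or be isomerised to the ethyl ketone. The fallback sets out from 21 and runs the ring closure on a protected substrate. TESOTf and 2,6-lutidine (CH2Cl2, −78 °C; secondary OH only) give the silyl ether (1S)-1-[(1S,2R,5S)-2-hydroxy-5-methyl-2-(propan-2-yl)-5-{(1R)-1-[(triethylsilyl)oxy]prop-2-en-1-yl}cyclopentyl]-3-methylbut-3-en-1-yl (2Z)-2-methylbut-2-enoate F5. Ring-closing metathesis with Hoveyda–Grubbs II (toluene, 80 °C) gives (3R,3aS,4S,8R,8aS)-3-hydroxy-6,8a-dimethyl-3-(propan-2-yl)-8-[(triethylsilyl)oxy]-1,2,3,3a,4,5,8,8a-octahydroazulen-4-yl (2Z)-2-methylbut-2-enoate F6. HF·pyridine (THF, 0 °C) then returns to the route at 22.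

**Further compounds**
F1 | step 5 | (3S)-3-(dimethoxymethyl)-3-methylcyclopent-1-en-1-yl acetate | C1=C(OC(C)=O)CC[C@]1(C)C(OC)OC
F2 | step 5 | lithium (3S)-3-(dimethoxymethyl)-3-methylcyclopent-1-en-1-olate | C1=C(O[Li])CC[C@]1(C)C(OC)OC
F3 | step 10 | (1S)-1-[(1S,2R,5S)-2-hydroxy-5-[(1S)-1-hydroxyprop-2-en-1-yl]-5-methyl-2-(propan-2-yl)cyclopentyl]-3-methylbut-3-en-1-yl (2Z)-2-methylbut-2-enoate | C=C(C)C[C@H](OC(=O)/C(C)=C\C)[C@H]1[C@](O)(C(C)C)CC[C@]1(C)[C@@H](O)C=C
F4 | step 10 | (1S)-1-[(1S,2R,5S)-2-hydroxy-5-methyl-5-(prop-2-enoyl)-2-(propan-2-yl)cyclopentyl]-3-methylbut-3-en-1-yl (2Z)-2-methylbut-2-enoate | C=C(C)C[C@H](OC(=O)/C(C)=C\C)[C@H]1[C@](O)(C(C)C)CC[C@]1(C)C(=O)C=C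
F5 | step 11 | (1S)-1-[(1S,2R,5S)-2-hydroxy-5-methyl-2-(propan-2-yl)-5-{(1R)-1-[(triethylsilyl)oxy]prop-2-en-1-yl}cyclopentyl]-3-methylbut-3-en-1-yl (2Z)-2-methylbut-2-enoate | C=C(C)C[C@H](OC(=O)/C(C)=C\C)[C@H]1[C@](O)(C(C)C)CC[C@]1(C)[C@H](O[Si](CC)(CC)CC)C=C
F6 | step 11 | (3R,3aS,4S,8R,8aS)-3-hydroxy-6,8a-dimethyl-3-(propan-2-yl)-8-[(triethylsilyl)oxy]-1,2,3,3a,4,5,8,8a-octahydroazulen-4-yl (2Z)-2-methylbut-2-enoate | C/C=C(/C)C(=O)O[C@H]1CC(C)=C[C@@H](O[Si](CC)(CC)CC)[C@@]2(C)CC[C@@](O)(C(C)C)[C@H]12
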